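**Remark on the chemistry (assumption):** the target is taken in the open para-quinone methide form that the SMILES shows, not as the ring-closed 6,6-diaryl-6H-benzo[c]chromene that the ring B 2'-hydroxyl could form by adding to the methide carbon.

Atom labels used below: ring A is the central benzene. C1 bears the diarylmethylene carbon C7, C2 bears ring B (2,4-dihydroxyphenyl, C1'–C6'), C3 and C4 bear hydrogen, C5 bears CH2OH and C6 bears the alkyne to ring C (4-hydroxyphenyl). Ring D is the 4-hydroxyphenyl group on C7 and ring E is the cyclohexadienone. Compound numbers 1–18 are those of the steps and of the compound list.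

## Analysis of the target

Selaginellin F (18) has no ring fusion. Ring A carries four carbon substituents on the contiguous carbons C5, C6, C1 and C2: a hydroxymethyl group, an arylethynyl group (ring C), the diarylmethylene carbon C7 and ring B. C7 is the exocyclic carbon of a para-quinone methide built from ring E and ring D. There is no stereocentre, and the C7=C double bond has no geometric isomers because ring E is symmetric. The sensitive groups are the quinone methide (it adds nucleophiles and hydride), four phenols and one benzylic alcohol, and a diarylalkyne whose neighbour at C5 is a hydroxymethyl group that can add across it under metal or strong acid catalysis. The difficulty is the crowding at C1, which sits between an aryl and an alkynyl group and must carry a fully substituted carbon, together with the need to place four different groups on neighbouring ring A carbons without isomers. The strategy rests on two facts. First, C1 and C2 are adjacent and both bear carbon substituents, with the sp carbon on C6 next to C1, so a C1≡C2 aryne can take ring B as a nucleophile at C2 and a diaryl ketone as an electrophile at C1. Second, the quinone methide is simply the dehydration product of a triaryl carbinol that has a para-hydroxyl group.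

## Retrosynthetic reasoning

**18 to 17.** The C7=ring E double bond is traced back to a C7–OH triaryl carbinol, and all six hydroxyl groups are masked as MOM ethers. No skeletal bond is cut. The gain is that the electrophilic quinone methide appears only in the last operation, where one acid treatment has to remove six acetals and ionise the carbinol.

**17 to 8, 13 and 12.** The two bonds cut are C2–C1' (to ring B) and C1–C7. They are adjacent, they are the two most hindered bonds of ring A, and cutting them leaves a symmetric ketone (12), a simple aryllithium (13) and a trisubstituted fluoroarene (8). The forward reaction has to do four things in one flask: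
- lithiate 8 at the C1–H between fluorine and the alkyne, giving 14;
- expel fluoride to give aryne 15;
- add 13 at C2 only, giving the C1-lithiated biaryl 16;
- make 16 add to 12.

Cutting the alkyne or the C5 carbon instead would leave the hard C1/C2 pattern unsolved. The base for the lithiation is an alkyllithium and not a lithium amide. The amine left behind by an amide base would carry protons between aryllithiums and let the lithium of 13 move to the more acidic position between its two oxygens.

**13 to 10 to 9, and 12 to 11.** 13 comes from bromide 10 by bromine–lithium exchange, which fixes the lithium at the carbon para to one oxygen and ortho to the other. Direct deprotonation would go between the oxygens. 10 and 12 are the MOM ethers of the commercial phenols 9 and 11.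

**8 to 7.** Both MOM ethers of 8, the phenolic one and the benzylic one, are put on in one operation from diol 7.

**7 to 5 and 6.** The C(sp)–C(sp2) bond to ring C is cut. A Sonogashira coupling of the terminal alkyne 5 with iodide 6 forms it at room temperature, and the C–F bond is inert to palladium.

**5 to 3 (through 4) to 1 and 2.** The ring A alkyne carbon comes from a Sonogashira coupling of the commercial bromide 1 with silylacetylene 2. In 1 the bromine, the fluorine and the formyl carbon already stand where C6, C2 and the C5 carbon are needed. The aldehyde is reduced before the silyl group is taken off, so that a free 2-ethynylbenzaldehyde never forms.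

## Alternatives that were turned down

**Alternative 1: hexadehydro-Diels–Alder aryne trapped by a phenol.**
- Disconnection: ring A itself is taken apart at C4–C5 and C1–C6, into a 1,3-diyne (C1 to C4) and an alkyne (C5≡C6) joined by an ester tether, and the C2–C1' bond is cut as well.
- Forward key step: heating the tetrayne 5-[tri(propan-2-yl)silyl]penta-2,4-diyn-1-yl 6-[4-(methoxymethoxy)phenyl]-6-oxohexa-2,4-diynoate A1 would close ring A as a C2≡C3 aryne fused to a five-membered lactone. Resorcinol A2 would then add by a phenol ene reaction to give the phthalide A3.
- For: no metal, no protecting group on ring B, and ring A plus the C2–ring B bond formed in one thermal operation. On atom economy and tolerance of free phenols it is stronger than the chosen route.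
- Against: A1 holds two 1,3-diynes, so two cycloaromatisation pairings compete. The aryne must take ring B at C2 and hydrogen at C3, and A2 must react through its C4 and not through C2 or oxygen. The lactone carbonyl of A3 sits on C4, which is C–H in 18, so a carbon has to be excised after lactone opening. Ring C and the second aryl group on C7 are still missing (silyl removal, Sonogashira coupling, aryl addition to the ketone).
- Comparison: the chosen strategy buys ring A ready-made, gives the complete carbon skeleton in its key step and needs one step after it, whereas A3 needs at least five more.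

**Alternative 2: ester-tethered palladium C–H arylation.**
- Disconnection: only C2–C1' is cut, with the C1 carboxyl carbon tied to the ring B 2'-oxygen as an aryl ester.
- Forward key step: the aryl ester A4 (3-(methoxymethoxy)phenyl 6-chloro-3-[(methoxymethoxy)methyl]-2-{[4-(methoxymethoxy)phenyl]ethynyl}benzoate) would cyclise by oxidative addition of the C2–Cl bond, concerted metalation–deprotonation at the ring B C–H para to the OMOM group and reductive elimination, giving the benzo[c]chromen-6-one A5.
- For: the tether fixes which carbons are joined, the lactone carbonyl is C7 at a useful oxidation level, and the 2'-oxygen is delivered at the same time. Two aryl nucleophiles added to A5 would give the carbinol. On certainty of the regiochemistry of the biaryl bond it is stronger than an intermolecular aryne addition.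
- Against: A4 already needs four contiguous substituents on ring A (chloride, ester, alkyne, protected hydroxymethyl), so the hard pattern is only moved into the precursor, and no short path to it from a commercial arene is apparent. The hot, basic conditions that an aryl chloride needs endanger the aryl ester (acyl transfer) and the diarylalkyne (carbopalladation). Ring B offers a second ortho C–H between its two oxygens. Double addition to the hindered lactone carbonyl of A5 may stop after the first aryl group.
- Comparison: the chosen strategy forms C2–C1' and C1–C7 together, from a fluoroarene that is four steps from 1.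

**Alternative 3: Catellani ortho-carboxylation with alkynyl termination.**
- Disconnection: the C5–carboxyl and C6–C(sp) bonds are cut, while the C1 and C2 substituents are already present in the iodide A6 ([3-iodo-2',4'-bis(methoxymethoxy)[1,1'-biphenyl]-2-yl][4-(methoxymethoxy)phenyl]methanone).
- Forward key step: oxidative addition at C6–I, palladacycle formation at C5–H through a transient strained-olefin mediator, isopropoxycarbonylation at C5, extrusion of the mediator and alkynyl termination at C6 would give the keto ester A7.
- For: catalytic, two adjacent bonds per cycle, and ring C enters late, which is convenient for analogues. On modularity and functional-group tolerance it is stronger than organolithium chemistry.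
- Against: the key step makes the easier pair of bonds. The hard ones (C1–C7 and C2–C1') must already exist in A6, a 1,2,3-trisubstituted iodoarene with a hindered diaryl ketone that needs its own multi-step solution. After A7, an aryl nucleophile has to add to the ketone beside the ester, and the ester then has to be reduced beside the alkyne and the carbinol.
- Comparison: the chosen strategy is shorter and concentrates its risk in one step.

Key step: step 7

## Route

**Step 1**
Reactants: 1 2-bromo-4-fluorobenzaldehyde; 2 ethynyltrimethylsilane
Product: 3 4-fluoro-2-[(trimethylsilyl)ethynyl]benzaldehyde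
Conditions: PdCl2(PPh3)2 (cat.), CuI (cat.), Et3N/THF, 50 °C
Reagents that add atoms: none
Why: Sonogashira coupling; the C–Br bond ortho to the formyl group is activated for oxidative addition to zerovalent palladium, and the C–F bond is inert under these conditions.

**Step 2**
Reactants: 3 4-fluoro-2-[(trimethylsilyl)ethynyl]benzaldehyde
Product: 5 (2-ethynyl-4-fluorophenyl)methanol, via silylated benzyl alcohol 4 (not isolated)
Conditions: NaBH4, MeOH, 0 °C; then K2CO3 (cat.), rt
Reagents that add atoms: none
Why: Chemoselective hydride reduction of the aldehyde, then methoxide-induced protodesilylation of the alkyne in the same flask; reducing first avoids a free 2-ethynylbenzaldehyde, which cyclises easily.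

**Step 3**
Reactants: 5 (2-ethynyl-4-fluorophenyl)methanol; 6 4-iodophenol
Product: 7 4-{[5-fluoro-2-(hydroxymethyl)phenyl]ethynyl}phenol
Conditions: PdCl2(PPh3)2 (cat.), CuI (cat.), Et3N/THF, degassed, rt
Reagents that add atoms: none
Why: Sonogashira coupling of an aryl iodide, which proceeds at room temperature and tolerates the free phenol and the benzylic alcohol; the low temperature should keep the hydroxymethyl group from adding across the alkyne.

**Step 4**
Reactants: 7 4-{[5-fluoro-2-(hydroxymethyl)phenyl]ethynyl}phenol
Product: 8 4-fluoro-2-{[4-(methoxymethoxy)phenyl]ethynyl}-1-[(methoxymethoxy)methyl]benzene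
Conditions: MOMCl (3 equiv), iPr2NEt, CH2Cl2, 0 °C → rt
Reagents that add atoms: chloromethyl methyl ether (MOMCl), COCCl
Why: O-alkylation of the phenol and of the primary alcohol by the oxocarbenium-like chloromethyl ether (MOM protection); both hydroxyl groups are unhindered, so one operation should protect both.

**Step 5**
Reactants: 9 4-bromobenzene-1,3-diol (4-bromoresorcinol)
Product: 10 1-bromo-2,4-bis(methoxymethoxy)benzene
Conditions: MOMCl (2.5 equiv), iPr2NEt, CH2Cl2, 0 °C → rt
Reagents that add atoms: chloromethyl methyl ether (MOMCl), COCCl
Why: MOM protection of both phenols; the acetal oxygens later stabilise the aryllithium and chelate lithium in the key step.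

**Step 6**
Reactants: 11 bis(4-hydroxyphenyl)methanone (4,4'-dihydroxybenzophenone)
Product: 12 bis[4-(methoxymethoxy)phenyl]methanone
Conditions: MOMCl (2.5 equiv), iPr2NEt, DMF, 0 °C → rt
Reagents that add atoms: chloromethyl methyl ether (MOMCl), COCCl
Why: MOM protection of two acidic phenols; the resulting ketone is non-enolisable and carries no acidic hydrogen.

**Step 7**
Reactants: 8 4-fluoro-2-{[4-(methoxymethoxy)phenyl]ethynyl}-1-[(methoxymethoxy)methyl]benzene; 10 1-bromo-2,4-bis(methoxymethoxy)benzene; 12 bis[4-(methoxymethoxy)phenyl]methanone
Product: 17 {2',4'-bis(methoxymethoxy)-4-[(methoxymethoxy)methyl]-3-{[4-(methoxymethoxy)phenyl]ethynyl}[1,1'-biphenyl]-2-yl}bis[4-(methoxymethoxy)phenyl]methanol, via ring B aryllithium 13 (not isolated), via fluoroaryllithium 14 (not isolated), via alkynyl aryne 15 (not isolated), via biaryllithium 16 (not isolated)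
Conditions: 10 (1.5 equiv), t-BuLi (2 equiv per Br), THF, −78 °C; separately 8, n-BuLi (1.05 equiv), THF, −78 °C; combine, −78 → −20 °C; then LaCl3·2LiCl, 12 (2 equiv), THF, −78 °C → rt; aq. NH4Cl
Reagents that add atoms: none
Why: n-BuLi removes the ring A C1–H of 8, the most acidic one because it lies between fluorine and the sp carbon of the alkyne, and an alkyllithium is used instead of a lithium amide so that no N–H proton carrier is present that could move the lithium of 13 to the position between its two oxygens. On warming, 14 loses LiF to give the C1≡C2 aryne 15, and 13 attacks it at C2, the carbon remote from the alkyne, because the σ-withdrawing sp substituent on C6 distorts the aryne toward attack at the distal carbon, shields C1 and stabilises the carbanion that develops next to it. The resulting C1 aryllithium 16, held by the 2'-OMOM oxygen of ring B in a six-membered chelate, is converted by LaCl3·2LiCl into a less basic and more oxophilic aryllanthanum species that should add to the non-enolisable ketone 12 instead of passing an electron to it. The closest known reaction type is the anionic aryne biaryl coupling: ortho-lithiation of a haloarene, loss of lithium halide, carbolithiation of the aryne by an aryllithium and capture of the new ortho-lithiated biaryl by a carbonyl electrophile. No ring is closed and no stereocentre is formed. Three selectivities are needed: the site of deprotonation (secured by the double activation of C1–H at −78 °C), the direction of addition to 15 (secured by the alkynyl group on C6), and reaction of 15 with 13 in preference to 14 (secured by an excess of 13 and slow aryne release on warming).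

**Step 8**
Reactants: 17 {2',4'-bis(methoxymethoxy)-4-[(methoxymethoxy)methyl]-3-{[4-(methoxymethoxy)phenyl]ethynyl}[1,1'-biphenyl]-2-yl}bis[4-(methoxymethoxy)phenyl]methanol
Product: 18 Selaginellin F, 4-[{2',4'-dihydroxy-4-(hydroxymethyl)-3-[(4-hydroxyphenyl)ethynyl][1,1'-biphenyl]-2-yl}(4-hydroxyphenyl)methylidene]cyclohexa-2,5-dien-1-one
Conditions: HCl (6 M aq.), MeOH/THF, 45 °C; then dilute with water, extract
Reagents that add atoms: none
Why: Acid-catalysed transacetalisation to methanol removes all six MOM groups, and the triaryl carbinol ionises to a trityl-type cation that loses the proton of a para-hydroxyl group on work-up to give the quinone methide (E1 dehydration, fuchsone formation); rings D and E are interchangeable, so only one product can form.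

## Compound list

1 | 2-bromo-4-fluorobenzaldehyde | O=Cc1ccc(F)cc1Br | starting material
2 | ethynyltrimethylsilane | C#C[Si](C)(C)C | starting material
3 | 4-fluoro-2-[(trimethylsilyl)ethynyl]benzaldehyde | O=Cc1ccc(F)cc1C#C[Si](C)(C)C | intermediate
4 | {4-fluoro-2-[(trimethylsilyl)ethynyl]phenyl}methanol | OCc1ccc(F)cc1C#C[Si](C)(C)C | intermediate
5 | (2-ethynyl-4-fluorophenyl)methanol | OCc1ccc(F)cc1C#C | intermediate
6 | 4-iodophenol | Oc1ccc(I)cc1 | starting material
7 | 4-{[5-fluoro-2-(hydroxymethyl)phenyl]ethynyl}phenol | OCc1ccc(F)cc1C#Cc1ccc(O)cc1 | intermediate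
8 | 4-fluoro-2-{[4-(methoxymethoxy)phenyl]ethynyl}-1-[(methoxymethoxy)methyl]benzene | COCOCc1ccc(F)cc1C#Cc1ccc(OCOC)cc1 | intermediate
9 | 4-bromobenzene-1,3-diol (4-bromoresorcinol) | Oc1ccc(Br)c(O)c1 | starting material
10 | 1-bromo-2,4-bis(methoxymethoxy)benzene | COCOc1ccc(Br)c(OCOC)c1 | intermediate
11 | bis(4-hydroxyphenyl)methanone (4,4'-dihydroxybenzophenone) | O=C(c1ccc(O)cc1)c1ccc(O)cc1 | starting material
12 | bis[4-(methoxymethoxy)phenyl]methanone | O=C(c1ccc(OCOC)cc1)c1ccc(OCOC)cc1 | intermediate
13 | [2,4-bis(methoxymethoxy)phenyl]lithium | [Li]c1ccc(OCOC)cc1OCOC | intermediate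
14 | (6-fluoro-2-{[4-(methoxymethoxy)phenyl]ethynyl}-3-[(methoxymethoxy)methyl]phenyl)lithium | [Li]c1c(F)ccc(COCOC)c1C#Cc1ccc(OCOC)cc1 | intermediate
15 | 3-{[4-(methoxymethoxy)phenyl]ethynyl}-4-[(methoxymethoxy)methyl]-1,2-didehydrobenzene | C1(C#Cc2ccc(OCOC)cc2)=C(COCOC)C=CC#C1 | intermediate
16 | {2',4'-bis(methoxymethoxy)-4-[(methoxymethoxy)methyl]-3-{[4-(methoxymethoxy)phenyl]ethynyl}[1,1'-biphenyl]-2-yl}lithium | [Li]c1c(-c2ccc(OCOC)cc2OCOC)ccc(COCOC)c1C#Cc1ccc(OCOC)cc1 | intermediate
17 | {2',4'-bis(methoxymethoxy)-4-[(methoxymethoxy)methyl]-3-{[4-(methoxymethoxy)phenyl]ethynyl}[1,1'-biphenyl]-2-yl}bis[4-(methoxymethoxy)phenyl]methanol | OC(c1ccc(OCOC)cc1)(c1ccc(OCOC)cc1)c1c(-c2ccc(OCOC)cc2OCOC)ccc(COCOC)c1C#Cc1ccc(OCOC)cc1 | intermediate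
18 | Selaginellin F, 4-[{2',4'-dihydroxy-4-(hydroxymethyl)-3-[(4-hydroxyphenyl)ethynyl][1,1'-biphenyl]-2-yl}(4-hydroxyphenyl)methylidene]cyclohexa-2,5-dien-1-one | O=C1C=CC(=C(c2ccc(O)cc2)c2c(-c3ccc(O)cc3O)ccc(CO)c2C#Cc2ccc(O)cc2)C=C1 | target

## Step count and least certain steps

Total: 8 steps. Longest linear sequence: 6 steps (steps 1, 2, 3, 4, 7 and 8); steps 5 and 6 are one-step side branches.

**Step 7 (key step).** The most likely failure is that the doubly ortho-substituted organometallic 16 does not add to the diaryl ketone 12 but is protonated or transfers an electron to it, so that the biaryl lacking C7 builds up. Lesser risks are addition of the alkyllithium across the alkyne before deprotonation is complete and loss of regiocontrol in the addition to 15. The fallback leaves the route at 16 and returns at 17. 16, generated exactly as in step 7, is trapped at −78 °C with the small and more electrophilic commercial 4-(methoxymethoxy)benzaldehyde in place of 12. After work-up this should give the racemic secondary carbinol {2',4'-bis(methoxymethoxy)-4-[(methoxymethoxy)methyl]-3-{[4-(methoxymethoxy)phenyl]ethynyl}[1,1'-biphenyl]-2-yl}[4-(methoxymethoxy)phenyl]methanol F1. Oxidation with Dess–Martin periodinane (NaHCO3, CH2Cl2) should give the ketone {2',4'-bis(methoxymethoxy)-4-[(methoxymethoxy)methyl]-3-{[4-(methoxymethoxy)phenyl]ethynyl}[1,1'-biphenyl]-2-yl}[4-(methoxymethoxy)phenyl]methanone F2. Addition of [4-(methoxymethoxy)phenyl]lithium F3 (from commercial 1-bromo-4-(methoxymethoxy)benzene and t-BuLi, THF, −78 °C, with LaCl3·2LiCl) to F2 then gives 17. In this sequence the hindered centre is the electrophile and the nucleophile is small, at the price of two more steps.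

**Step 8.** The most likely failure is that cleavage of the aliphatic acetal at C5 lags behind that of the five aryl acetals. The longer or hotter acid treatment then needed could let the C5 hydroxymethyl group add across the neighbouring alkyne or let the ring B 2'-hydroxyl close onto C7. The fallback leaves the route at 17 and returns at 18. The acetals are removed without protic acid by TMSOTf and 2,2'-bipyridyl in CH2Cl2 at 0 °C followed by water, which cleaves aryl and alkyl MOM ethers through silyl ether and pyridinium intermediates. This should give the free carbinol {2',4'-dihydroxy-4-(hydroxymethyl)-3-[(4-hydroxyphenyl)ethynyl][1,1'-biphenyl]-2-yl}bis(4-hydroxyphenyl)methanol F4. F4 is then dehydrated in a separate, mild operation (catalytic AcOH in warm EtOAc, or on silica) to 18.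

**Step 3.** The most likely failure is cycloisomerisation: under copper and palladium catalysis the free hydroxymethyl group of 5 or 7 adds across the alkyne, and 5 can also dimerise oxidatively. The fallback leaves the route at 6 and 1 and returns at 8.
- 6 is protected (MOMCl, iPr2NEt, CH2Cl2) as 1-iodo-4-(methoxymethoxy)benzene F5.
- F5 is coupled with 2 (PdCl2(PPh3)2, CuI, Et3N, rt) to trimethyl{[4-(methoxymethoxy)phenyl]ethynyl}silane F6, which is desilylated (K2CO3, MeOH) to 1-ethynyl-4-(methoxymethoxy)benzene F7.
- Sonogashira coupling of F7 with bromide 1 (PdCl2(PPh3)2, CuI, Et3N/THF, 50 °C) should give 4-fluoro-2-{[4-(methoxymethoxy)phenyl]ethynyl}benzaldehyde F8.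
- NaBH4 in MeOH reduces F8 to (4-fluoro-2-{[4-(methoxymethoxy)phenyl]ethynyl}phenyl)methanol F9, and MOM protection of F9 gives 8.

No hydroxyl group then stands next to the alkyne during a metal-catalysed step, at the price of two more steps.

## Further compounds

F1 | step 7 | {2',4'-bis(methoxymethoxy)-4-[(methoxymethoxy)methyl]-3-{[4-(methoxymethoxy)phenyl]ethynyl}[1,1'-biphenyl]-2-yl}[4-(methoxymethoxy)phenyl]methanol (racemic) | OC(c1ccc(OCOC)cc1)c1c(-c2ccc(OCOC)cc2OCOC)ccc(COCOC)c1C#Cc1ccc(OCOC)cc1
F2 | step 7 | {2',4'-bis(methoxymethoxy)-4-[(methoxymethoxy)methyl]-3-{[4-(methoxymethoxy)phenyl]ethynyl}[1,1'-biphenyl]-2-yl}[4-(methoxymethoxy)phenyl]methanone | O=C(c1ccc(OCOC)cc1)c1c(-c2ccc(OCOC)cc2OCOC)ccc(COCOC)c1C#Cc1ccc(OCOC)cc1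
F3 | step 7 | [4-(methoxymethoxy)phenyl]lithium | [Li]c1ccc(OCOC)cc1
F4 | step 8 | {2',4'-dihydroxy-4-(hydroxymethyl)-3-[(4-hydroxyphenyl)ethynyl][1,1'-biphenyl]-2-yl}bis(4-hydroxyphenyl)methanol | OC(c1ccc(O)cc1)(c1ccc(O)cc1)c1c(-c2ccc(O)cc2O)ccc(CO)c1C#Cc1ccc(O)cc1
F5 | step 3 | 1-iodo-4-(methoxymethoxy)benzene | COCOc1ccc(I)cc1
F6 | step 3 | trimethyl{[4-(methoxymethoxy)phenyl]ethynyl}silane | COCOc1ccc(C#C[Si](C)(C)C)cc1
F7 | step 3 | 1-ethynyl-4-(methoxymethoxy)benzene | COCOc1ccc(C#C)cc1
F8 | step 3 | 4-fluoro-2-{[4-(methoxymethoxy)phenyl]ethynyl}benzaldehyde | O=Cc1ccc(F)cc1C#Cc1ccc(OCOC)cc1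
F9 | step 3 | (4-fluoro-2-{[4-(methoxymethoxy)phenyl]ethynyl}phenyl)methanol | OCc1ccc(F)cc1C#Cc1ccc(OCOC)cc1
A1 | alternative 1 | 5-[tri(propan-2-yl)silyl]penta-2,4-diyn-1-yl 6-[4-(methoxymethoxy)phenyl]-6-oxohexa-2,4-diynoate | O=C(c1ccc(OCOC)cc1)C#CC#CC(=O)OCC#CC#C[Si](C(C)C)(C(C)C)C(C)C
A2 | alternative 1 | benzene-1,3-diol (resorcinol) | Oc1cccc(O)c1
A3 | alternative 1 | 6-(2,4-dihydroxyphenyl)-5-[4-(methoxymethoxy)benzoyl]-4-{[tri(propan-2-yl)silyl]ethynyl}-2-benzofuran-1(3H)-one | O=C(c1ccc(OCOC)cc1)c1c(-c2ccc(O)cc2O)cc2C(=O)OCc2c1C#C[Si](C(C)C)(C(C)C)C(C)C
A4 | alternative 2 | 3-(methoxymethoxy)phenyl 6-chloro-3-[(methoxymethoxy)methyl]-2-{[4-(methoxymethoxy)phenyl]ethynyl}benzoate | O=C(Oc1cccc(OCOC)c1)c1c(Cl)ccc(COCOC)c1C#Cc1ccc(OCOC)cc1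
A5 | alternative 2 | 3-(methoxymethoxy)-8-[(methoxymethoxy)methyl]-7-{[4-(methoxymethoxy)phenyl]ethynyl}-6H-benzo[c]chromen-6-one | O=C1Oc2cc(OCOC)ccc2-c2ccc(COCOC)c(C#Cc3ccc(OCOC)cc3)c21
A6 | alternative 3 | [3-iodo-2',4'-bis(methoxymethoxy)[1,1'-biphenyl]-2-yl][4-(methoxymethoxy)phenyl]methanone | O=C(c1ccc(OCOC)cc1)c1c(I)cccc1-c1ccc(OCOC)cc1OCOC
A7 | alternative 3 | propan-2-yl 2-[4-(methoxymethoxy)benzoyl]-2',4'-bis(methoxymethoxy)-3-{[4-(methoxymethoxy)phenyl]ethynyl}[1,1'-biphenyl]-4-carboxylate | O=C(c1ccc(OCOC)cc1)c1c(C#Cc2ccc(OCOC)cc2)c(C(=O)OC(C)C)ccc1-c1ccc(OCOC)cc1OCOC
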